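## Structural features

- Target 14 is a diaryl ether of two catechol units. Ring B (C1–C6) carries OH at C1, Br at C2, C3, C4 and C5, and the ether oxygen at C6. Ring A (C1'–C6') carries the ether oxygen at C1', OH at C2', and Br at C3' and C5'.
- There is no stereocentre and no ring beyond the two benzenes, so the whole problem is constitutional.
- Ring B is hexasubstituted. The ether oxygen is flanked by C1–OH and C5–Br on ring B and by C2'–OH on ring A, so three of its four ortho positions are filled.
- The fragile groups are the six C–Br bonds, which are open to metal insertion, halogen–metal exchange and reduction. The two acidic phenols are also fragile: they can be oxidised to quinoid species, and as phenoxides they can displace the C5 bromide to close a dibenzodioxin.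
- The real difficulty is the hindered C6–O bond to an electron-poor, fully substituted ring, together with the unequal 4 + 2 distribution of bromine over two rings with the same oxygenation pattern.
- The key step exploits three features. C2–C5 of ring B is a contiguous tetrabromobutadiene unit. C1–C6 is a vicinally dioxygenated two-carbon unit. The oxygens on C6 and on C2' are ortho to each other on ring A, so C1, C6 and the two ring A oxygens map onto a 1,4-benzodioxin in which only the C1–O(C2') bond has been opened.
- The ring A bromines are ortho and para to C2'–OH and ring B has no free position, so they can be introduced last.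

## Logic of the disconnections

**14 ⇒ 12 (through 13).**
- Bonds cut: C3'–Br and C5'–Br.
- Reason: both carbons are activated by C2'–OH, and ring B is blocked.
- Gain: ring A becomes unsubstituted and traceable to a symmetric precursor, so the question of which ring A oxygen is etherified disappears.
- Demand: the free OH must direct more strongly than the ether oxygen, and substitution must stop after two bromines.

**12 ⇒ 5 + 8 (through 11, 10 and 9), the key disconnection.**
- Bonds cut: C1–C2 and C5–C6 of ring B. In the same retrosynthetic move the bond from C1 to the oxygen on C2' is restored.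
- In one sentence: ring B is built by cycloaddition of 8 onto the alkene of 5 with loss of SO2, and the dioxin ring opens on aromatization to reveal the diaryl ether.
- Reason: all four bromines come in one symmetric piece. The C6–O bond descends from an ordinary alkyl aryl ether bond, so no aryl–oxygen coupling is needed.
- Gain: a hexasubstituted arene and a hindered ether are reduced to two small compounds, each one or two steps from commercial material.
- Demand: an electron-poor diene must meet an electron-rich alkene, SO2 must leave, and the opening must break C1–OAr and not C1–OSi.

**5 ⇒ 4.**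
- Bond cut: O–Si.
- Reason: the trioxygenated alkene of 5 is the enol form of 4.
- Gain: a stable carbonyl compound.
- Demand: O-silylation without a free enolate that could expel aryloxide.

**4 ⇒ 1 + 2 (through 3).**
- Bonds cut: the acyl C–O bond and the O–CH2 bond.
- Reason: both are standard ester and ether bonds to the two equivalent oxygens of 1.
- Gain: two commodity chemicals.
- Demand: ring closure must win over oligomerization.

**8 ⇒ 6 (through 7).**
- Bonds cut: the two S=O bonds.
- Reason: 6 is commercial and already holds the four bromines.
- Gain: no bromination of ring B is ever needed.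
- Demand: an oxidant strong enough for a deactivated thiophene.

## Other disconnections considered

**Alternative 1:** the polar cut of the C6–O (or C1'–O) ether bond, which is the first that comes to mind.
- Forward key step: an Ullmann-type coupling with CuI (monovalent copper) of an ortho-haloanisole with an ortho-methoxyphenol. This gives bis(2-methoxyphenyl) ether A1, followed by bromination and cleavage of both methyl ethers.
- The two rings of A1 are identical, so electrophilic bromination has no basis for placing four bromines on one ring and two on the other.
- If the bromines are set before the coupling, the metal must pick one carbon–halogen bond among several C–Br bonds. The phenoxide partner is also di-ortho-substituted and weakly nucleophilic, and a metal-free SNAr has no activating group.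
- Two protecting groups must also be carried. The chosen plan never forms an aryl–oxygen bond at a hindered centre.

**Alternative 2:** the same C6–O bond cut at the quinone oxidation level.
- Compound 12 is traced to the spiroketal 3',4',5',6'-tetrabromospiro[1,3-benzodioxole-2,1'-cyclohexa-3',5'-dien]-2'-one A3, to be made from 1 and tetrabromo-1,2-benzoquinone A2.
- Forward key step: ketalization of one carbonyl of A2 by both oxygens of 1. A two-electron reductive opening then expels one aryloxide alpha to the ketone and aromatizes ring B.
- The symmetry is attractive, but A2 is a high-potential quinone and 1 is an easily oxidised donor. Hydrogen and electron transfer between them should outrun ketalization.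
- Oxygen nucleophiles also attack A2 at C4 and C5 by addition–elimination of bromide.
- The reductant for the opening endangers the C–Br bonds.

**Alternative 3:** the radical cut of C6–O, as in the biosynthesis of brominated diphenyl ethers.
- Forward key step: an anodic cross-coupling of 3,5-dibromocatechol A4, through the oxygen on C1', with the free ortho carbon of 2,3,4,5-tetrabromophenol A5, leading directly to 14.
- It is the shortest route on paper, but it needs four selectivities at once: cross- over homo-coupling, C–O over C–C bond formation, one oxygen of A4 over the other, and survival of the oxidisable product.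
- A4 should be oxidised to its ortho-quinone at a lower potential than that of productive coupling.
- A5 is itself not a simple compound to obtain.
- In the chosen plan every one of these choices is fixed by connectivity.

Key step: step 4

Remark on the chemistry: 14 has no stereocentre. Compounds 9, 10, 11 and F8 are racemic and drawn as one enantiomer. For 9 the isomer with the benzodioxin oxygens endo is drawn, although the endo or exo sense is open and is erased in the next event.

## Steps

Step 1
Reactants: 1 catechol (benzene-1,2-diol); 2 chloroacetyl chloride
Product: 4 1,4-benzodioxin-2(3H)-one, via 2-hydroxyphenyl chloroacetate 3 (not isolated)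
Conditions: Et3N (2.2 equiv), MeCN (0.05 M), 0 °C then 60 °C
Reagents that add atoms: none
Why: O-acylation of one of the two equivalent OH groups of 1 gives 3, whose remaining phenol closes the six-membered ring by an intramolecular Williamson reaction (6-exo-tet SN2 at the activated alpha-chloro ester carbon). The symmetry of 1 removes any regiochemical question, and dilution suppresses oligomeric esters.

Step 2
Reactants: 4 1,4-benzodioxin-2(3H)-one
Product: 5 2-(tert-butyldimethylsilyloxy)-1,4-benzodioxine
Conditions: TBSOTf (1.2 equiv), Et3N (1.6 equiv), Et2O, 0 to 23 °C; pentane, filtration, used without chromatography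
Reagents that add atoms: tert-butyldimethylsilyl triflate, CC(C)(C)[Si](C)(C)OS(=O)(=O)C(F)(F)F
Why: Soft enolization: silylation of the lactone carbonyl oxygen acidifies C3–H2, which is also flanked by O4, and Et3N removes the proton to give the O-silyl ketene acetal. No free aryl ester enolate is formed, so loss of aryloxide to a ketene (E1cB) is avoided. The bulky silyl group favours O- over C-silylation, and the ring fixes the alkene geometry.

Step 3
Reactants: 6 tetrabromothiophene
Product: 8 tetrabromothiophene 1,1-dioxide, via tetrabromothiophene 1-oxide 7 (not isolated)
Conditions: urea·H2O2, (CF3CO)2O, MeCN/CH2Cl2, 0 to 23 °C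
Reagents that add atoms: urea–hydrogen peroxide, NC(N)=O.OO (source of both sulfone oxygens, passed on through trifluoroperacetic acid, OOC(=O)C(F)(F)F, formed in the flask)
Why: Electrophilic oxygen transfer from trifluoroperacetic acid is the established way to oxidise thiophenes deactivated by electron-withdrawing groups. The non-aromatic S-oxide 7 is oxidised faster than 6, so it should not accumulate and dimerize. As in other tetrahalothiophene dioxides, the four halogens keep 8 from self-cycloaddition.

Step 4
Reactants: 5 2-(tert-butyldimethylsilyloxy)-1,4-benzodioxine; 8 tetrabromothiophene 1,1-dioxide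
Product: 12 2,3,4,5-tetrabromo-6-(2-hydroxyphenoxy)phenol, via bridged sulfone cycloadduct 9 (not isolated), via silyloxy dihydrodibenzodioxin 10 (not isolated), via 6-aryloxy cyclohexadienone 11 (not isolated)
Conditions: 5 (1.3 equiv), PhMe, N2 sweep, 23 to 60 °C (−SO2); then Bu4NF/AcOH (1:1, 1.5 equiv), THF, 0 °C
Reagents that add atoms: none
Why: The diene of 8 is non-aromatic and strongly LUMO-lowered by the sulfone and four bromines, while the C2=C3 alkene of 5 carries three oxygen donors, so the pair should combine in an inverse-electron-demand Diels–Alder reaction that forms the C1–C2 and C5–C6 bonds of ring B and gives 9. Cheletropic loss of SO2 from 9 then gives the cyclohexadiene 10; the closest known reaction type is the annulation of alkenes and enol ethers with tetrahalothiophene 1,1-dioxides, in which a leaving group on the former alkene carbon is lost on aromatization. Ring B is thus closed as a six-membered carbocycle by a suprafacial [4+2] cycloaddition, concerted or strongly asynchronous through a zwitterion, both courses ending in the same ring. The stereocentres are transient: C4a and C10a of 10 are cis because the alkene of 5 is locked in its ring and adds suprafacially, the bridgeheads of 9 follow from the bridge, the endo or exo sense is immaterial, and none survives in 12. No regioselectivity is needed, since 8 has C2v symmetry and both orientations of 5 give the same constitution. The selectivity that is needed is cleavage of C4a–O5 and not of C4a–OSi: fluoride takes the silicon, and the hemiketal alkoxide so formed has the aryloxide O5 as its only leaving group, so that it collapses to 11, which enolizes to 12 with gain of aromaticity. The substrate is biased the same way without fluoride, because in 10 the C10a–H bond is anti to C4a–O5 and syn to C4a–OSi, aryloxide is the better nucleofuge, and the silyloxy group is the better donor to a cation at C4a. Acetic acid keeps both phenols of 12 protonated, which prevents displacement of the C5 bromide by the ring A oxygen, and no metal or reductant is present that could touch a C–Br bond.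

Step 5
Reactants: 12 2,3,4,5-tetrabromo-6-(2-hydroxyphenoxy)phenol
Product: 14 2,3,4,5-tetrabromo-6-(3,5-dibromo-2-hydroxyphenoxy)phenol (target), via 5'-monobromide 13 (not isolated)
Conditions: Br2 (2.05 equiv), AcOH, 15 to 23 °C; aq. NaHSO3
Reagents that add atoms: bromine, BrBr
Why: Electrophilic aromatic bromination directed by the free C2'–OH, first para (C5', giving 13) and then ortho (C3'). Ring B has no free position, and the lone pairs of the ether oxygen are drawn towards the electron-poor ring B, so it is the weaker director. Two bromines deactivate ring A against a third, and the reductive work-up returns any ipso-brominated dienone to the phenol.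

## Compound list

1 | catechol | Oc1ccccc1O | starting material
2 | chloroacetyl chloride | ClCC(Cl)=O | starting material
3 | 2-hydroxyphenyl chloroacetate | Oc1ccccc1OC(=O)CCl | intermediate
4 | 1,4-benzodioxin-2(3H)-one | O=C1COc2ccccc2O1 | intermediate
5 | 2-(tert-butyldimethylsilyloxy)-1,4-benzodioxine | CC(C)(C)[Si](C)(C)OC1=COc2ccccc2O1 | intermediate
6 | tetrabromothiophene | Brc1sc(Br)c(Br)c1Br | starting material
7 | tetrabromothiophene 1-oxide | O=S1C(Br)=C(Br)C(Br)=C1Br | intermediate
8 | tetrabromothiophene 1,1-dioxide | O=S1(=O)C(Br)=C(Br)C(Br)=C1Br | intermediate
9 | 1,2,3,4-tetrabromo-4a-(tert-butyldimethylsilyloxy)-1,4,4a,10a-tetrahydro-1,4-epithiodibenzo[b,e][1,4]dioxine 11,11-dioxide (racemic, cis ring fusion) | CC(C)(C)[Si](C)(C)O[C@@]12Oc3ccccc3O[C@@H]1[C@]4(Br)C(Br)=C(Br)[C@@]2(Br)S4(=O)=O | intermediate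
10 | cis-1,2,3,4-tetrabromo-4a-(tert-butyldimethylsilyloxy)-4a,10a-dihydrodibenzo[b,e][1,4]dioxine (racemic) | CC(C)(C)[Si](C)(C)O[C@@]12Oc3ccccc3O[C@@H]1C(Br)=C(Br)C(Br)=C2Br | intermediate
11 | 2,3,4,5-tetrabromo-6-(2-hydroxyphenoxy)cyclohexa-2,4-dien-1-one (racemic) | Oc1ccccc1O[C@H]1C(=O)C(Br)=C(Br)C(Br)=C1Br | intermediate
12 | 2,3,4,5-tetrabromo-6-(2-hydroxyphenoxy)phenol | Oc1ccccc1Oc1c(O)c(Br)c(Br)c(Br)c1Br | intermediate
13 | 2,3,4,5-tetrabromo-6-(5-bromo-2-hydroxyphenoxy)phenol | Oc1ccc(Br)cc1Oc1c(O)c(Br)c(Br)c(Br)c1Br | intermediate
14 | 2,3,4,5-tetrabromo-6-(3,5-dibromo-2-hydroxyphenoxy)phenol | Oc1c(Br)cc(Br)cc1Oc1c(O)c(Br)c(Br)c(Br)c1Br | target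

## Step count and least certain steps

Total step count: 5. Longest linear sequence: 4 (steps 1, 2, 4 and 5). Step 3 is a one-step branch that joins at step 4.

**Step 4 (key step).**

Four processes could go wrong:
- The nucleophilic ketene acetal may attack a bromine atom of 8 (halophilic attack) or transfer an electron instead of cycloadding.
- The SO2 set free may consume the ketene acetal by an ene-type silyl transfer. The N2 sweep and the excess of 5 are there to counter this.
- Trace acid may trigger aromatization of 10 by loss of silanol, with both ring C–O bonds kept. This would waste material and lead into a toxic compound class.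
- The trisubstituted alkene may add too slowly at a temperature that 10 tolerates.

The fallback gives up the ring construction and forms the ether bond with a trivalent iodine reagent. It sets out from 1 and comes back at 12.
- Exhaustive bromination of 1 (Br2, AcOH) gives tetrabromocatechol F1.
- Monomethylation (MeI, 1 equiv, Li2CO3, DMF) gives 2,3,4,5-tetrabromo-6-methoxyphenol F2. The symmetry of F1 allows only one mono-ether.
- Metal-free O-arylation of F2 (KOtBu, THF) uses bis(2-methoxyphenyl)iodonium tetrafluoroborate F3. F3 is made from 2-iodoanisole and 2-methoxyphenylboronic acid with mCPBA and BF3·OEt2.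
- The arylation gives 1,2,3,4-tetrabromo-5-methoxy-6-(2-methoxyphenoxy)benzene F4 without touching a C–Br bond.
- BBr3 in CH2Cl2 cleaves both methyl ethers to 12.

**Step 2.**

Likely failures are competing C-silylation, opening of the aryl ester through a ketene if free enolate forms, and hydrolysis of the ketene acetal during handling.

The fallback replaces the cyclic aryl ester by an open-chain alkyl ester, whose enolization is routine. It sets out from 4 and comes back at 12.
- Methanolysis of 4 (MeOH, cat. Et3N) gives methyl 2-(2-hydroxyphenoxy)acetate F5.
- TBSCl and imidazole give methyl 2-[2-(tert-butyldimethylsilyloxy)phenoxy]acetate F6.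
- LDA then TBSCl (THF, DMPU, −78 °C) gives the ketene silyl acetal (Z)-1-methoxy-1-(tert-butyldimethylsilyloxy)-2-[2-(tert-butyldimethylsilyloxy)phenoxy]ethene F7. The Z geometry is expected from the chelated enolate and has no bearing on the outcome.
- Cycloaddition of F7 with 8 and loss of SO2 gives 1,2,3,4-tetrabromo-5-methoxy-5-(tert-butyldimethylsilyloxy)-6-[2-(tert-butyldimethylsilyloxy)phenoxy]cyclohexa-1,3-diene F8.
- Bu4NF/AcOH removes both silyl groups from F8. The hemiketal expels methanol and the dienone enolizes to 12.

**Step 5.**

Likely failures are insufficient site selectivity between the positions activated by C2'–OH and those activated by the ether oxygen, a third bromination of ring A, and oxidative dearomatization of the electron-rich phenol by bromine.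

The fallback carries the ring A bromines in from the start, so their positions are fixed by connectivity. It sets out from 8, which meets a new dienophile, and comes back at 14.
- Commercial 3,5-dibromosalicylaldehyde is protected (MOMCl, iPr2NEt) to give 3,5-dibromo-2-(methoxymethoxy)benzaldehyde F9.
- Baeyer–Villiger oxidation (mCPBA) gives 3,5-dibromo-2-(methoxymethoxy)phenyl formate F10.
- K2CO3 in MeOH gives 3,5-dibromo-2-(methoxymethoxy)phenol F11.
- Methyl bromoacetate and K2CO3 give methyl 2-[3,5-dibromo-2-(methoxymethoxy)phenoxy]acetate F12.
- TsOH·H2O in hot toluene removes the acetal to give methyl 2-(3,5-dibromo-2-hydroxyphenoxy)acetate F13. F13 lactonizes in the same flask to 6,8-dibromo-1,4-benzodioxin-2(3H)-one F14.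
- TBSOTf and Et3N give 6,8-dibromo-2-(tert-butyldimethylsilyloxy)-1,4-benzodioxine F15.
- Under the conditions of step 4, F15 and 8 give 14 directly. The acyl oxygen that is expelled is the one ortho and para to the two bromines.

## Further compounds

F1 | step 4 | tetrabromocatechol | Oc1c(O)c(Br)c(Br)c(Br)c1Br
F2 | step 4 | 2,3,4,5-tetrabromo-6-methoxyphenol | COc1c(O)c(Br)c(Br)c(Br)c1Br
F3 | step 4 | bis(2-methoxyphenyl)iodonium tetrafluoroborate | COc1ccccc1[I+]c1ccccc1OC.F[B-](F)(F)F
F4 | step 4 | 1,2,3,4-tetrabromo-5-methoxy-6-(2-methoxyphenoxy)benzene | COc1ccccc1Oc1c(OC)c(Br)c(Br)c(Br)c1Br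
F5 | step 2 | methyl 2-(2-hydroxyphenoxy)acetate | COC(=O)COc1ccccc1O
F6 | step 2 | methyl 2-[2-(tert-butyldimethylsilyloxy)phenoxy]acetate | COC(=O)COc1ccccc1O[Si](C)(C)C(C)(C)C
F7 | step 2 | (Z)-1-methoxy-1-(tert-butyldimethylsilyloxy)-2-[2-(tert-butyldimethylsilyloxy)phenoxy]ethene | CO/C(O[Si](C)(C)C(C)(C)C)=C/Oc1ccccc1O[Si](C)(C)C(C)(C)C
F8 | step 2 | 1,2,3,4-tetrabromo-5-methoxy-5-(tert-butyldimethylsilyloxy)-6-[2-(tert-butyldimethylsilyloxy)phenoxy]cyclohexa-1,3-diene (racemic, silyloxy cis to aryloxy) | CO[C@@]1(O[Si](C)(C)C(C)(C)C)[C@H](Oc2ccccc2O[Si](C)(C)C(C)(C)C)C(Br)=C(Br)C(Br)=C1Br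
F9 | step 5 | 3,5-dibromo-2-(methoxymethoxy)benzaldehyde | COCOc1c(Br)cc(Br)cc1C=O
F10 | step 5 | 3,5-dibromo-2-(methoxymethoxy)phenyl formate | COCOc1c(Br)cc(Br)cc1OC=O
F11 | step 5 | 3,5-dibromo-2-(methoxymethoxy)phenol | COCOc1c(Br)cc(Br)cc1O
F12 | step 5 | methyl 2-[3,5-dibromo-2-(methoxymethoxy)phenoxy]acetate | COCOc1c(Br)cc(Br)cc1OCC(=O)OC
F13 | step 5 | methyl 2-(3,5-dibromo-2-hydroxyphenoxy)acetate | COC(=O)COc1cc(Br)cc(Br)c1O
F14 | step 5 | 6,8-dibromo-1,4-benzodioxin-2(3H)-one | O=C1COc2cc(Br)cc(Br)c2O1
F15 | step 5 | 6,8-dibromo-2-(tert-butyldimethylsilyloxy)-1,4-benzodioxine | CC(C)(C)[Si](C)(C)OC1=COc2cc(Br)cc(Br)c2O1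
A1 | alternative 1 | bis(2-methoxyphenyl) ether | COc1ccccc1Oc1ccccc1OC
A2 | alternative 2 | tetrabromo-1,2-benzoquinone | O=C1C(=O)C(Br)=C(Br)C(Br)=C1Br
A3 | alternative 2 | 3',4',5',6'-tetrabromospiro[1,3-benzodioxole-2,1'-cyclohexa-3',5'-dien]-2'-one | O=C1C(Br)=C(Br)C(Br)=C(Br)C12Oc3ccccc3O2
A4 | alternative 3 | 3,5-dibromocatechol | Oc1cc(Br)cc(Br)c1O
A5 | alternative 3 | 2,3,4,5-tetrabromophenol | Oc1cc(Br)c(Br)c(Br)c1Br
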